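**Retrosynthetic overview**

1. The last step forms the C11–O bond: a stereospecific 1,3-hydroxyl shift (C13–OH to C11–OH) on an allylic triol, which also creates the (E)-C12=C13 alkene. C14 is therefore carried through the route as an ordinary aldol α-centre and becomes allylic only at the end.
2. The allylic triol comes from a tris-silylated bis-pyrone. The right pyrone is closed by C–O cyclodehydration of a 1,3,5-triketone, made by Claisen union of an East β-diketone dianion (Evans syn-aldol with propanal, then pentan-3-one) with a central Weinreb amide.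
3. The central Weinreb amide comes from an Evans syn-aldol on an (E)-enal. The enal comes from a pyrone-bearing 1,1-disubstituted alkene by Rh-catalysed hydroboration, oxidation and Wittig reaction.
4. The left pyrone is closed by C–O cyclodehydration of a triketone from the dianion of 4-methylheptane-3,5-dione and the Weinreb amide of an Evans anti-aldol adduct of methacrolein.
5. Ring order: left pyrone first (step 4), right pyrone second (step 15); the final step forms no ring.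

Assumption: 4-methylheptane-3,5-dione and both enantiomers of 4-benzyl-3-propionyloxazolidin-2-one are bought as catalogue compounds; locants C1–C23 follow the polyketide backbone (C1 = CH3 of the ethyl on the left pyrone, C3–C7 = left pyrone carbons, C8–C14 = linker, C15–C19 = right pyrone carbons, C20–C23 = side chain).

**Route**

Step 1
Reactants: 1 (R)-4-benzyl-3-propionyloxazolidin-2-one; 2 methacrolein
Product: 4 (R)-4-benzyl-3-[(2S,3R)-3-hydroxy-2,4-dimethylpent-4-enoyl]oxazolidin-2-one, via O-trimethylsilyl aldol adduct 3 (not isolated)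
Conditions: MgCl2 (0.2 equiv), Et3N, TMSCl, EtOAc, 23 °C; then 1 M HCl/THF
Reagents that add atoms: none
Why: MgCl2-catalysed Evans anti-aldol (soft enolisation, TMSCl turnover): the chelated (Z)-magnesium enolate is attacked by the non-enolisable enal through a boat transition state on the face opposite the benzyl group, which sets C8 and C9 anti with the required absolute sense.

Step 2
Reactants: 4 anti-aldol imide
Product: 5 (2S,3R)-3-hydroxy-N-methoxy-N,2,4-trimethylpent-4-enamide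
Conditions: MeONHMe·HCl, AlMe3, CH2Cl2/THF, −20 → 0 °C; Rochelle salt work-up
Reagents that add atoms: N,O-dimethylhydroxylamine hydrochloride, CNOC.Cl
Why: Weinreb transamidation with the aluminium amide, assisted by the free β-hydroxyl, removes the auxiliary without epimerising C8.

Step 3
Reactants: 5 hydroxy Weinreb amide
Product: 6 (2S,3R)-3-[(tert-butyldimethylsilyl)oxy]-N-methoxy-N,2,4-trimethylpent-4-enamide
Conditions: TBSOTf, 2,6-lutidine, CH2Cl2, −78 → 0 °C
Reagents that add atoms: tert-butyldimethylsilyl trifluoromethanesulfonate, CC(C)(C)[Si](C)(C)OS(=O)(=O)C(F)(F)F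
Why: Silylation of the secondary allylic alcohol blocks retro-aldol and alkoxide chemistry in the next, strongly basic step.

Step 4
Reactants: 6 silyl Weinreb amide; 7 4-methylheptane-3,5-dione
Product: 9 2-[(2S,3R)-3-[(tert-butyldimethylsilyl)oxy]-4-methylpent-4-en-2-yl]-6-ethyl-3,5-dimethyl-4H-pyran-4-one, via triketone 8 (not isolated)
Conditions: 7, LDA (2.1 equiv per 7), THF, −78 → 0 °C; then 6, −78 → −20 °C; AcOH quench; crude 8, PPh3, CCl4, THF, 23 °C
Reagents that add atoms: none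
Why: Claisen-type acylation of the β-diketone dianion at its terminal carbon by the Weinreb amide gives the 1,3,5-triketone, and Appel-type cyclodehydration (PPh3/CCl4) then forms the ring C–O bond of the left γ-pyrone under neutral conditions that leave C8 alone.

Step 5
Reactants: 9 pyrone alkene
Product: 11 2-[(2S,3S,4R)-3-[(tert-butyldimethylsilyl)oxy]-5-hydroxy-4-methylpentan-2-yl]-6-ethyl-3,5-dimethyl-4H-pyran-4-one, via catechol boronate 10 (not isolated)
Conditions: catecholborane, RhCl(PPh3)3 (3 mol%), THF, 23 °C; then NaOH, H2O2, 0 °C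
Reagents that add atoms: hydrogen peroxide, OO
Why: Rh(I)-catalysed hydroboration with catecholborane followed by oxidation is syn-selective for 1,1-disubstituted allylic silyl ethers, so the C10 methyl centre is set syn to the C9 oxygen while the tetrasubstituted pyrone double bonds stay untouched.

Step 6
Reactants: 11 primary alcohol
Product: 12 (2S,3R,4S)-3-[(tert-butyldimethylsilyl)oxy]-4-(6-ethyl-3,5-dimethyl-4-oxo-4H-pyran-2-yl)-2-methylpentanal
Conditions: Dess–Martin periodinane, CH2Cl2, 0 → 23 °C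
Reagents that add atoms: none
Why: Dess–Martin oxidation is neutral and stops at the aldehyde without epimerising C10.

Step 7
Reactants: 12 aldehyde; 13 2-(triphenyl-λ5-phosphanylidene)propanal
Product: 14 (2E,4R,5S,6S)-5-[(tert-butyldimethylsilyl)oxy]-6-(6-ethyl-3,5-dimethyl-4-oxo-4H-pyran-2-yl)-2,4-dimethylhept-2-enal
Conditions: toluene, 90 °C
Reagents that add atoms: none
Why: Wittig olefination with the stabilised, α-branched ylide gives the (E)-trisubstituted enal that the final chirality transfer needs.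

Step 8
Reactants: 14 enal; 1 (R)-4-benzyl-3-propionyloxazolidin-2-one
Product: 15 (R)-4-benzyl-3-[(2R,3R,4E,6R,7S,8S)-7-[(tert-butyldimethylsilyl)oxy]-8-(6-ethyl-3,5-dimethyl-4-oxo-4H-pyran-2-yl)-3-hydroxy-2,4,6-trimethylnon-4-enoyl]oxazolidin-2-one
Conditions: 1, Bu2BOTf, iPr2NEt, CH2Cl2, −78 → 0 °C; then 14, −78 → 0 °C; pH 7 buffer, MeOH, H2O2, 0 °C
Reagents that add atoms: none
Why: Evans syn-aldol: the (Z)-dibutylboron enolate reacts through a Zimmerman–Traxler chair under control of the (R)-auxiliary, setting C14 (R) and C13 (R) irrespective of the remote C10 centre.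

Step 9
Reactants: 15 syn-aldol imide
Product: 16 (2R,3R,4E,6R,7S,8S)-7-[(tert-butyldimethylsilyl)oxy]-8-(6-ethyl-3,5-dimethyl-4-oxo-4H-pyran-2-yl)-3-hydroxy-N-methoxy-N,2,4,6-tetramethylnon-4-enamide
Conditions: MeONHMe·HCl, AlMe3, CH2Cl2/THF, −20 → 0 °C; Rochelle salt work-up
Reagents that add atoms: N,O-dimethylhydroxylamine hydrochloride, CNOC.Cl
Why: Weinreb transamidation directed by the free C13 hydroxyl releases the auxiliary and gives an acyl donor that stops at mono-addition.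

Step 10
Reactants: 16 hydroxy Weinreb amide
Product: 17 (2R,3R,4E,6R,7S,8S)-3,7-bis[(tert-butyldimethylsilyl)oxy]-8-(6-ethyl-3,5-dimethyl-4-oxo-4H-pyran-2-yl)-N-methoxy-N,2,4,6-tetramethylnon-4-enamide
Conditions: TBSOTf, 2,6-lutidine, CH2Cl2, −78 → 0 °C
Reagents that add atoms: tert-butyldimethylsilyl trifluoromethanesulfonate, CC(C)(C)[Si](C)(C)OS(=O)(=O)C(F)(F)F
Why: Silylation protects the allylic C13 hydroxyl so that C14 survives the basic Claisen step as a normal β-silyloxy α-methyl acyl centre.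

Step 11
Reactants: 18 (S)-4-benzyl-3-propionyloxazolidin-2-one; 19 propanal
Product: 20 (S)-4-benzyl-3-[(2S,3R)-3-hydroxy-2-methylpentanoyl]oxazolidin-2-one
Conditions: 18, Bu2BOTf, iPr2NEt, CH2Cl2, −78 → 0 °C; then 19, −78 → 0 °C; pH 7 buffer, MeOH, H2O2, 0 °C
Reagents that add atoms: none
Why: Evans syn-aldol through the (Z)-boron enolate chair with the (S)-auxiliary sets C20 (S) and C21 (R).

Step 12
Reactants: 20 East aldol imide
Product: 21 (2S,3R)-3-hydroxy-N-methoxy-N,2-dimethylpentanamide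
Conditions: MeONHMe·HCl, AlMe3, CH2Cl2/THF, −20 → 0 °C; Rochelle salt work-up
Reagents that add atoms: N,O-dimethylhydroxylamine hydrochloride, CNOC.Cl
Why: Weinreb transamidation assisted by the β-hydroxyl removes the auxiliary without epimerisation.

Step 13
Reactants: 21 East hydroxy Weinreb amide
Product: 22 (2S,3R)-3-[(tert-butyldimethylsilyl)oxy]-N-methoxy-N,2-dimethylpentanamide
Conditions: TBSOTf, 2,6-lutidine, CH2Cl2, −78 → 0 °C
Reagents that add atoms: tert-butyldimethylsilyl trifluoromethanesulfonate, CC(C)(C)[Si](C)(C)OS(=O)(=O)C(F)(F)F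
Why: Silyl protection prevents retro-aldol and β-elimination in the two enolate steps that follow.

Step 14
Reactants: 22 East silyl Weinreb amide; 23 pentan-3-one
Product: 24 (6S,7R)-7-[(tert-butyldimethylsilyl)oxy]-4,6-dimethylnonane-3,5-dione
Conditions: 23, LDA, THF, −78 °C; then 22, −78 → −20 °C; AcOH quench
Reagents that add atoms: none
Why: Claisen-type C-acylation of the ketone lithium enolate by the Weinreb amide stops at the chelated tetrahedral adduct, so the β-diketone appears only on work-up and C20/C21 are untouched.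

Step 15
Reactants: 17 central bis-silyl Weinreb amide; 24 East β-diketone
Product: 26 2-[(2R,3R,4E,6R,7S,8S)-3,7-bis[(tert-butyldimethylsilyl)oxy]-8-(6-ethyl-3,5-dimethyl-4-oxo-4H-pyran-2-yl)-4,6-dimethylnon-4-en-2-yl]-6-[(2S,3R)-3-[(tert-butyldimethylsilyl)oxy]pentan-2-yl]-3,5-dimethyl-4H-pyran-4-one, via triketone 25 (not isolated)
Conditions: 24 (2 equiv), LDA (4.2 equiv), THF, −78 → 0 °C; then 17, −78 → −20 °C; AcOH quench; crude 25, PPh3, CCl4, THF, 23 °C
Reagents that add atoms: none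
Why: The kinetic dianion of 24 (C18, then the ethyl CH2 = C16) is acylated at C16 by the Weinreb amide (Claisen type), and Appel-type cyclodehydration of the C15/C17/C19 triketone closes the ring C–O bond of the right γ-pyrone; C14 is a β-silyloxy centre here and does not scramble.

Step 16
Reactants: 26 tris-silyl bis-pyrone
Product: 27 2-[(2R,3R,4E,6R,7S,8S)-8-(6-ethyl-3,5-dimethyl-4-oxo-4H-pyran-2-yl)-3,7-dihydroxy-4,6-dimethylnon-4-en-2-yl]-6-[(2S,3R)-3-hydroxypentan-2-yl]-3,5-dimethyl-4H-pyran-4-one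
Conditions: HF·pyridine, pyridine/THF, 0 → 23 °C
Reagents that add atoms: none
Why: Fluoride-mediated desilylation removes all three TBS ethers in a buffered acidic medium that avoids the base-induced β-elimination toward the pyrones that TBAF would risk.

Step 17
Reactants: 27 allylic triol
Product: 29 target 2-[(2R,3E,5S,6S,7S,8S)-8-(6-ethyl-3,5-dimethyl-4-oxo-4H-pyran-2-yl)-5,7-dihydroxy-4,6-dimethylnon-3-en-2-yl]-6-[(2S,3R)-3-hydroxypentan-2-yl]-3,5-dimethyl-4H-pyran-4-one, via cyclic phenylboronate 28 (not isolated)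
Conditions: Ph3SiOReO3 (5 mol%), PhB(OH)2 (1.5 equiv), 4 Å MS, CH2Cl2, −50 → 0 °C; then pinacol, MeOH, 23 °C
Reagents that add atoms: none
Why: Proposed new method: a boronic-acid-gated, chirality-transferring rhenium(VII) 1,3-hydroxyl transposition — the C13 allylic alcohol forms an allyl perrhenate that undergoes a suprafacial [3,3] shift through a chair with the C14 substituent pseudo-equatorial, delivering oxygen to C11 ((13R) → (11S)) and forming the (E)-C12=C13 alkene; the new C11–OH and the C9–OH are captured at once as a six-membered phenylboronate (trigonal boron tolerates the 9,11-anti relationship) that has no free allylic OH to re-enter the perrhenate manifold, so the otherwise thermoneutral equilibrium is pulled forward under kinetic control and pinacol exchange then frees the diol; closest known reaction type: rhenium-oxo-catalysed 1,3-transposition of allylic alcohols ([3,3] of allyl perrhenates), whose acetal-trapped variant is thermodynamically controlled and gives 1,3-syn diols.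

**Compound list**

1 | (R)-4-benzyl-3-propionyloxazolidin-2-one | CCC(=O)N1[C@H](Cc2ccccc2)COC1=O | starting material
2 | methacrolein (2-methylprop-2-enal) | C=C(C)C=O | starting material
3 | (R)-4-benzyl-3-[(2S,3R)-2,4-dimethyl-3-[(trimethylsilyl)oxy]pent-4-enoyl]oxazolidin-2-one | O=C([C@@H](C)[C@@H](O[Si](C)(C)C)C(C)=C)N1[C@H](Cc2ccccc2)COC1=O | intermediate
4 | (R)-4-benzyl-3-[(2S,3R)-3-hydroxy-2,4-dimethylpent-4-enoyl]oxazolidin-2-one | O=C([C@@H](C)[C@@H](O)C(C)=C)N1[C@H](Cc2ccccc2)COC1=O | intermediate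
5 | (2S,3R)-3-hydroxy-N-methoxy-N,2,4-trimethylpent-4-enamide | CON(C)C(=O)[C@@H](C)[C@@H](O)C(C)=C | intermediate
6 | (2S,3R)-3-[(tert-butyldimethylsilyl)oxy]-N-methoxy-N,2,4-trimethylpent-4-enamide | CON(C)C(=O)[C@@H](C)[C@@H](O[Si](C)(C)C(C)(C)C)C(C)=C | intermediate
7 | 4-methylheptane-3,5-dione | CCC(=O)C(C)C(=O)CC | starting material
8 | (8S,9R)-9-[(tert-butyldimethylsilyl)oxy]-4,6,8,10-tetramethylundec-10-ene-3,5,7-trione (C4/C6 epimers and enol tautomers) | CCC(=O)C(C)C(=O)C(C)C(=O)[C@@H](C)[C@@H](O[Si](C)(C)C(C)(C)C)C(C)=C | intermediate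
9 | 2-[(2S,3R)-3-[(tert-butyldimethylsilyl)oxy]-4-methylpent-4-en-2-yl]-6-ethyl-3,5-dimethyl-4H-pyran-4-one | CCc1oc([C@@H](C)[C@@H](O[Si](C)(C)C(C)(C)C)C(C)=C)c(C)c(=O)c1C | intermediate
10 | 2-[(2S,3S,4R)-5-(1,3,2-benzodioxaborol-2-yl)-3-[(tert-butyldimethylsilyl)oxy]-4-methylpentan-2-yl]-6-ethyl-3,5-dimethyl-4H-pyran-4-one | CCc1oc([C@@H](C)[C@@H](O[Si](C)(C)C(C)(C)C)[C@H](C)CB2Oc3ccccc3O2)c(C)c(=O)c1C | intermediate
11 | 2-[(2S,3S,4R)-3-[(tert-butyldimethylsilyl)oxy]-5-hydroxy-4-methylpentan-2-yl]-6-ethyl-3,5-dimethyl-4H-pyran-4-one | CCc1oc([C@@H](C)[C@@H](O[Si](C)(C)C(C)(C)C)[C@H](C)CO)c(C)c(=O)c1C | intermediate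
12 | (2S,3R,4S)-3-[(tert-butyldimethylsilyl)oxy]-4-(6-ethyl-3,5-dimethyl-4-oxo-4H-pyran-2-yl)-2-methylpentanal | CCc1oc([C@@H](C)[C@@H](O[Si](C)(C)C(C)(C)C)[C@H](C)C=O)c(C)c(=O)c1C | intermediate
13 | 2-(triphenyl-λ5-phosphanylidene)propanal | CC(C=O)=P(c1ccccc1)(c1ccccc1)c1ccccc1 | starting material
14 | (2E,4R,5S,6S)-5-[(tert-butyldimethylsilyl)oxy]-6-(6-ethyl-3,5-dimethyl-4-oxo-4H-pyran-2-yl)-2,4-dimethylhept-2-enal | CCc1oc([C@@H](C)[C@@H](O[Si](C)(C)C(C)(C)C)[C@H](C)/C=C(\C)C=O)c(C)c(=O)c1C | intermediate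
15 | (R)-4-benzyl-3-[(2R,3R,4E,6R,7S,8S)-7-[(tert-butyldimethylsilyl)oxy]-8-(6-ethyl-3,5-dimethyl-4-oxo-4H-pyran-2-yl)-3-hydroxy-2,4,6-trimethylnon-4-enoyl]oxazolidin-2-one | CCc1oc([C@@H](C)[C@@H](O[Si](C)(C)C(C)(C)C)[C@H](C)/C=C(\C)[C@H](O)[C@@H](C)C(=O)N2[C@H](Cc3ccccc3)COC2=O)c(C)c(=O)c1C | intermediate
16 | (2R,3R,4E,6R,7S,8S)-7-[(tert-butyldimethylsilyl)oxy]-8-(6-ethyl-3,5-dimethyl-4-oxo-4H-pyran-2-yl)-3-hydroxy-N-methoxy-N,2,4,6-tetramethylnon-4-enamide | CCc1oc([C@@H](C)[C@@H](O[Si](C)(C)C(C)(C)C)[C@H](C)/C=C(\C)[C@H](O)[C@@H](C)C(=O)N(C)OC)c(C)c(=O)c1C | intermediate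
17 | (2R,3R,4E,6R,7S,8S)-3,7-bis[(tert-butyldimethylsilyl)oxy]-8-(6-ethyl-3,5-dimethyl-4-oxo-4H-pyran-2-yl)-N-methoxy-N,2,4,6-tetramethylnon-4-enamide | CCc1oc([C@@H](C)[C@@H](O[Si](C)(C)C(C)(C)C)[C@H](C)/C=C(\C)[C@H](O[Si](C)(C)C(C)(C)C)[C@@H](C)C(=O)N(C)OC)c(C)c(=O)c1C | intermediate
18 | (S)-4-benzyl-3-propionyloxazolidin-2-one | CCC(=O)N1[C@@H](Cc2ccccc2)COC1=O | starting material
19 | propanal | CCC=O | starting material
20 | (S)-4-benzyl-3-[(2S,3R)-3-hydroxy-2-methylpentanoyl]oxazolidin-2-one | O=C([C@@H](C)[C@H](O)CC)N1[C@@H](Cc2ccccc2)COC1=O | intermediate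
21 | (2S,3R)-3-hydroxy-N-methoxy-N,2-dimethylpentanamide | CON(C)C(=O)[C@@H](C)[C@H](O)CC | intermediate
22 | (2S,3R)-3-[(tert-butyldimethylsilyl)oxy]-N-methoxy-N,2-dimethylpentanamide | CON(C)C(=O)[C@@H](C)[C@H](O[Si](C)(C)C(C)(C)C)CC | intermediate
23 | pentan-3-one | CCC(=O)CC | starting material
24 | (6S,7R)-7-[(tert-butyldimethylsilyl)oxy]-4,6-dimethylnonane-3,5-dione (C4 epimers and enol tautomers) | CCC(=O)C(C)C(=O)[C@@H](C)[C@H](O[Si](C)(C)C(C)(C)C)CC | intermediate
25 | 2-[(2S,3S,4R,5E,7R,8R,14S,15R)-3,7,15-tris[(tert-butyldimethylsilyl)oxy]-4,6,8,10,12,14-hexamethyl-9,11,13-trioxoheptadec-5-en-2-yl]-6-ethyl-3,5-dimethyl-4H-pyran-4-one (C10/C12 epimers and enol tautomers) | CCc1oc([C@@H](C)[C@@H](O[Si](C)(C)C(C)(C)C)[C@H](C)/C=C(\C)[C@H](O[Si](C)(C)C(C)(C)C)[C@@H](C)C(=O)C(C)C(=O)C(C)C(=O)[C@@H](C)[C@H](O[Si](C)(C)C(C)(C)C)CC)c(C)c(=O)c1C | intermediate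
26 | 2-[(2R,3R,4E,6R,7S,8S)-3,7-bis[(tert-butyldimethylsilyl)oxy]-8-(6-ethyl-3,5-dimethyl-4-oxo-4H-pyran-2-yl)-4,6-dimethylnon-4-en-2-yl]-6-[(2S,3R)-3-[(tert-butyldimethylsilyl)oxy]pentan-2-yl]-3,5-dimethyl-4H-pyran-4-one | CCc1oc([C@@H](C)[C@@H](O[Si](C)(C)C(C)(C)C)[C@H](C)/C=C(\C)[C@H](O[Si](C)(C)C(C)(C)C)[C@@H](C)c2oc([C@@H](C)[C@H](O[Si](C)(C)C(C)(C)C)CC)c(C)c(=O)c2C)c(C)c(=O)c1C | intermediate
27 | 2-[(2R,3R,4E,6R,7S,8S)-8-(6-ethyl-3,5-dimethyl-4-oxo-4H-pyran-2-yl)-3,7-dihydroxy-4,6-dimethylnon-4-en-2-yl]-6-[(2S,3R)-3-hydroxypentan-2-yl]-3,5-dimethyl-4H-pyran-4-one | CCc1oc([C@@H](C)[C@@H](O)[C@H](C)/C=C(\C)[C@H](O)[C@@H](C)c2oc([C@@H](C)[C@H](O)CC)c(C)c(=O)c2C)c(C)c(=O)c1C | intermediate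
28 | cyclic phenylboronate of 29 (2-phenyl-1,3,2-dioxaborinane spanning the C9 and C11 oxygens, C21–OH free) | CCc1oc([C@@H](C)[C@@H](OB(c3ccccc3)O4)[C@H](C)[C@H]4/C(C)=C/[C@@H](C)c2oc([C@@H](C)[C@H](O)CC)c(C)c(=O)c2C)c(C)c(=O)c1C | intermediate
29 | 2-[(2R,3E,5S,6S,7S,8S)-8-(6-ethyl-3,5-dimethyl-4-oxo-4H-pyran-2-yl)-5,7-dihydroxy-4,6-dimethylnon-3-en-2-yl]-6-[(2S,3R)-3-hydroxypentan-2-yl]-3,5-dimethyl-4H-pyran-4-one (CNP0408419.2) | CCc1oc([C@@H](C)[C@@H](O)[C@H](C)[C@H](O)/C(C)=C/[C@@H](C)c2oc([C@@H](C)[C@H](O)CC)c(C)c(=O)c2C)c(C)c(=O)c1C | target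

**Step count and risks**

Total step count: 17. Longest linear sequence: 13 (steps 1–10, then 15–17).

The three steps most likely to fail:

Step 17 (the proposed new transposition). The perrhenate may ionise instead of rearranging, which would erode chirality transfer at C11 or eliminate toward the pyrone. The boronate may also fail to outpace the back reaction. The fallback uses known chemistry, sets out from 27 and comes back at 29. It abandons chirality transfer and sets C11 by oxidation and directed reduction. Re2O7 (cat.) with benzaldehyde dimethyl acetal in CH2Cl2 gives, under thermodynamic control, the all-cis 9,11-O-benzylidene acetal of the C11 epimer F1. Aqueous AcOH/THF releases the 11-epi triol F2. MnO2 oxidises only the allylic C11 alcohol to the C11 enone F3. Evans–Saksena reduction (Me4NBH(OAc)3, AcOH/MeCN, −30 °C), with hydride delivered from the C9 hydroxyl, gives the 9,11-anti diol 29.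

Step 15 (late Claisen and second pyrone closure). The Weinreb amide is α-branched and hindered. The excess dianion can deprotonate the left pyrone, with a risk of β-elimination across C8/C9, or epimerise C14. The fallback sets out from 17 and comes back at 25. DIBAL-H (THF, −78 °C) reduces 17 to the aldehyde F4. Aldol addition of the dianion of 24 at −78 °C is much faster than acyl transfer and gives the β-hydroxy diketone F5. Dess–Martin oxidation then gives triketone 25, which re-enters step 15 at the PPh3/CCl4 cyclodehydration.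

Step 5 (Rh-catalysed hydroboration next to a pyrone). The basic pyrone carbonyl may bind or be reduced by catecholborane, or it may erode the syn selectivity. The fallback sets out from 6 and comes back at 11. It moves the hydroboration ahead of pyrone construction so that borane and pyrone never meet. Catecholborane/RhCl(PPh3)3 on 6 gives the catechol boronate F6, which NaOH/H2O2 oxidises to the hydroxy amide F7. TESCl/imidazole gives the primary TES ether F8. The dianion of 7 followed by PPh3/CCl4 (as in step 4) gives, through the triketone F9, the pyrone F10. PPTS/MeOH removes only the primary TES group and returns 11.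

**Further compounds**

F1 | step 17 | 9,11-O-benzylidene acetal of 11-epi-29 (2-phenyl-1,3-dioxane, C2/C4/C6 substituents all cis) | CCc1oc([C@@H](C)[C@@H](O[C@@H](c3ccccc3)O4)[C@H](C)[C@@H]4/C(C)=C/[C@@H](C)c2oc([C@@H](C)[C@H](O)CC)c(C)c(=O)c2C)c(C)c(=O)c1C
F2 | step 17 | 11-epi-29, 2-[(2R,3E,5R,6S,7S,8S)-8-(6-ethyl-3,5-dimethyl-4-oxo-4H-pyran-2-yl)-5,7-dihydroxy-4,6-dimethylnon-3-en-2-yl]-6-[(2S,3R)-3-hydroxypentan-2-yl]-3,5-dimethyl-4H-pyran-4-one | CCc1oc([C@@H](C)[C@@H](O)[C@H](C)[C@@H](O)/C(C)=C/[C@@H](C)c2oc([C@@H](C)[C@H](O)CC)c(C)c(=O)c2C)c(C)c(=O)c1C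
F3 | step 17 | 2-[(2R,3E,6S,7R,8S)-8-(6-ethyl-3,5-dimethyl-4-oxo-4H-pyran-2-yl)-7-hydroxy-4,6-dimethyl-5-oxonon-3-en-2-yl]-6-[(2S,3R)-3-hydroxypentan-2-yl]-3,5-dimethyl-4H-pyran-4-one | CCc1oc([C@@H](C)[C@@H](O)[C@H](C)C(=O)/C(C)=C/[C@@H](C)c2oc([C@@H](C)[C@H](O)CC)c(C)c(=O)c2C)c(C)c(=O)c1C
F4 | step 15 | (2R,3R,4E,6R,7S,8S)-3,7-bis[(tert-butyldimethylsilyl)oxy]-8-(6-ethyl-3,5-dimethyl-4-oxo-4H-pyran-2-yl)-2,4,6-trimethylnon-4-enal | CCc1oc([C@@H](C)[C@@H](O[Si](C)(C)C(C)(C)C)[C@H](C)/C=C(\C)[C@H](O[Si](C)(C)C(C)(C)C)[C@@H](C)C=O)c(C)c(=O)c1C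
F5 | step 15 | C15-hydroxy analogue of triketone 25 (aldol adduct, mixture at C15/C16/C18) | CCc1oc([C@@H](C)[C@@H](O[Si](C)(C)C(C)(C)C)[C@H](C)/C=C(\C)[C@H](O[Si](C)(C)C(C)(C)C)[C@@H](C)C(O)C(C)C(=O)C(C)C(=O)[C@@H](C)[C@H](O[Si](C)(C)C(C)(C)C)CC)c(C)c(=O)c1C
F6 | step 5 | (2S,3S,4R)-5-(1,3,2-benzodioxaborol-2-yl)-3-[(tert-butyldimethylsilyl)oxy]-N-methoxy-N,2,4-trimethylpentanamide | CON(C)C(=O)[C@@H](C)[C@@H](O[Si](C)(C)C(C)(C)C)[C@H](C)CB1Oc2ccccc2O1
F7 | step 5 | (2S,3S,4R)-3-[(tert-butyldimethylsilyl)oxy]-5-hydroxy-N-methoxy-N,2,4-trimethylpentanamide | CON(C)C(=O)[C@@H](C)[C@@H](O[Si](C)(C)C(C)(C)C)[C@H](C)CO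
F8 | step 5 | (2S,3S,4R)-3-[(tert-butyldimethylsilyl)oxy]-N-methoxy-N,2,4-trimethyl-5-[(triethylsilyl)oxy]pentanamide | CON(C)C(=O)[C@@H](C)[C@@H](O[Si](C)(C)C(C)(C)C)[C@H](C)CO[Si](CC)(CC)CC
F9 | step 5 | (8S,9S,10R)-9-[(tert-butyldimethylsilyl)oxy]-4,6,8,10-tetramethyl-11-[(triethylsilyl)oxy]undecane-3,5,7-trione (C4/C6 epimers and enol tautomers) | CCC(=O)C(C)C(=O)C(C)C(=O)[C@@H](C)[C@@H](O[Si](C)(C)C(C)(C)C)[C@H](C)CO[Si](CC)(CC)CC
F10 | step 5 | 2-[(2S,3S,4R)-3-[(tert-butyldimethylsilyl)oxy]-4-methyl-5-[(triethylsilyl)oxy]pentan-2-yl]-6-ethyl-3,5-dimethyl-4H-pyran-4-one | CCc1oc([C@@H](C)[C@@H](O[Si](C)(C)C(C)(C)C)[C@H](C)CO[Si](CC)(CC)CC)c(C)c(=O)c1C
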